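(The earlier runs and the new flask were generated by integration with made-up constants; the scatter is artificial.)

- The ratio I start from is the cover r: partner charged, over starting material plus second substrate charged, on my assumption that each of those two spends partner mole for mole.

in all of them: catalyst 0.29 mM

| run | starting material | partner | second substrate | remark | time |
|---|---|---|---|---|---|
| winter | 0.33 M | 0.33 M | 0.22 M | run made earlier |  |
| spring | 0.22 M | 0.66 M | 0.22 M | run made earlier |  |
| grey | 0.22 M | 0.330 M | 0.440 M |  | 12 h |
| violet | 0.22 M | 0.330 M | 0.220 M |  | 12 h |

| run | time / h | starting material / % | target / % |
|---|---|---|---|
| winter | 1.33 | 16.5 | 24.5 |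
| winter | 2.50 | 10.1 | 29.6 |
| winter | 4.00 | 5.7 | 30.2 |
| winter | 5.00 | 4.3 | 32.4 |
| winter | 6.00 | 4.6 | 30.6 |
| winter | 8.00 | 2.7 | 33.8 |
| spring | 0.500 | 37.9 | 36.4 |
| spring | 1.00 | 20.7 | 47.3 |
| spring | 1.50 | 13.5 | 53.3 |
| spring | 2.50 | 3.7 | 58.2 |
| spring | 4.00 | 1.4 | 63.5 |
| spring | 8.00 | 0.2 | 64.5 |

(standard deviation of a reading: 1 percentage point)

1. which of these there is most of at the end, counted by the starting material in it, grey (target / starting material)
2. which of these there is most of at the end, counted by the starting material in it, violet (target / starting material)
3. how much there is at the end of the one of these that leads, in percent of the starting material charged: grey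
4. how much there is at the end of the one of these that leads, in percent of the starting material charged: violet



- Where r is below one, the partner charged falls short of the two claims together on my count, so I give the starting material the part of the partner that its charge claims. Target, in percent of the starting material charged, is then r times a factor g, the part of that claim that ends as target.
- The winter run has r = 0.600, and its last reading of target, 33.8%, gives 0.563 for g, the yield of target per unit of cover; this value carries the scatter of that reading.
- The spring run has r = 1.50, which is above one, so on my count partner meets both claims there. The rule gives 84.4% against a reading of 64.5%, so I use it below one only.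
- Violet has r = 0.750, so I expect 42.2% of target. Grey has r = 0.500, so I expect 28.2%, holding g at its winter value although the starting material charge differs.
- Winter's starting material stood at 2.7% after 8.00 h, less than its target, so I expect target to lead in both flasks at 12 h.
- The forecast also has target leading, but at 48% in grey and 48% in violet, which differs from my figures, with the words “Grey should be similar”.
- The flask gives target leading in grey with 30.7% against 4.84% of starting material, and target leading in violet with 42.6% against 2.17%.

    starting material + partner + catalyst → catalyst + target (k = 120 L² mol⁻² min⁻¹)
    second substrate + partner + catalyst → catalyst + second product (k = 140 L² mol⁻² min⁻¹)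
    2 starting material → homo dimer (k = 0.0520 L mol⁻¹ min⁻¹)

- In grey, half of the loss of starting material to homo dimer up to 12 h is done by 0.462 h, and by 6.00 h the step to target has 99.4% of its turnover up to 12 h behind it, with partner down to 1.96% of its charge. At 12 h in grey, partner, the limiting reagent there, stands at 0.120%, second substrate at 40.5%, and homo dimer, counted by the starting material in it, at 64.4%, while violet keeps 11.0% of its partner and 9.09% of its second substrate, with homo dimer at 55.3%. Yield over cover comes to 0.568 in violet and 0.614 in grey, against my 0.563.
- A neighbour of grey charged with 0.18 M of second substrate has r = 0.825, so g gives 46.4% of target. The computed flask gives 44.9%, with 18% of its partner left.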